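**Plan**

- Numbering: C1 is the ring CH; C2–C14 follow the 14-membered ring through Z-C3=C4(Me), E-C7=C8(CO2H) and E-C11=C12(Me); the side chain is C15(Me)=C16–C17–C18=C19Me2.
- Enabling feature: in the ring, C7=C8(CO2H)–C9H2–C10H2–C11=C12 is a 2-alkylidene ester whose C9 methylene is bonded to an allylic carbon. This is a Baylis–Hillman acrylate (C7–C8=C9) alkylated at C9 by a C10 allyl sulfone carbanion.
- Retrosynthesis: C10–H (from C10–SO2Ph) and CO2H (from CO2Me); then ring bond C9–C10, the only ring closure; then chain bonds C7–C8 (Baylis–Hillman), C4–C5 (B-alkyl Suzuki), C3=C4 (iodo-Wittig), C18=C19 (cross-metathesis), C1–C2 (Johnson–Claisen) and C16–C17 (allylboration), back to geranyl phenyl sulfone (C10–C16).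
- Forward: one linear chain is grown from geranyl phenyl sulfone at C16, C1, C3 and C7 in that order; the single ring is closed last, before ester hydrolysis and removal of the sulfonyl group.
- Stereochemistry: C16–OH (R) from reagent-controlled allylboration, relayed to C1 (R) together with E-C15=C16 by the chair Claisen; E-C11=C12 from the geranyl skeleton; Z-C3=C4 from the iodo ylide and a retentive coupling; E-C7=C8 from the elimination that ends the ring closure.

Key step: step 13

Assumption: the SMILES is read as 1R with 3Z, 7E (carboxyl trans to C6), 11E and 15E alkenes; C7 (28–31) and C10 (31–35) are carried as epimer mixtures because neither centre is stereogenic in the target.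

**Step 1**
Reactants: 1 geranyl bromide; 2 sodium benzenesulfinate
Product: 3 geranyl phenyl sulfone
Conditions: DMF, rt
Reagents that add atoms: sodium benzenesulfinate 2, [Na+].[O-]S(=O)c1ccccc1
Why: SN2 S-alkylation of the soft sulfur of the ambident sulfinate by the primary allylic bromide in DMF should give the sulfone with the E alkene untouched (sulfinate alkylation).

**Step 2**
Reactants: 3 geranyl phenyl sulfone
Product: 4 (2E,6E)-2,6-dimethyl-8-(phenylsulfonyl)octa-2,6-dien-1-ol
Conditions: SeO2 (cat.), t-BuOOH, salicylic acid (cat.), CH2Cl2, rt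
Reagents that add atoms: tert-butyl hydroperoxide, CC(C)(C)OO (oxygen passed on through catalytic SeO2, O=[Se]=O)
Why: Catalytic SeO2 allylic oxidation (ene reaction, then [2,3]-sigmatropic shift) should hydroxylate the (E)-methyl group of the electron-rich terminal isopropylidene, the alkene next to the sulfonylmethyl group being deactivated; any enal 5 formed alongside is taken into step 3.

**Step 3**
Reactants: 4 hydroxy sulfone
Product: 5 (2E,6E)-2,6-dimethyl-8-(phenylsulfonyl)octa-2,6-dienal
Conditions: MnO2, CH2Cl2, rt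
Reagents that add atoms: none
Why: Activated MnO2 oxidises a primary allylic alcohol to the enal selectively and without E/Z isomerisation (allylic alcohol oxidation).

**Step 4**
Reactants: 5 enal; 6 (+)-B-methoxydiisopinocampheylborane (from (−)-α-pinene); 7 allylmagnesium bromide
Product: 10 (4R,5E,9E)-5,9-dimethyl-11-(phenylsulfonyl)undeca-1,5,9-trien-4-ol, via allylborane 8 (not isolated), via borinate 9 (not isolated)
Conditions: 6 + 7, Et2O, −78 °C → rt; then 5, −78 °C; then NaOH, H2O2, rt
Reagents that add atoms: allylmagnesium bromide 7, C=CC[Mg]Br (allyl delivered as borane 8, C=CCB([C@H]1C[C@H]2C[C@@H]([C@@H]1C)C2(C)C)[C@H]1C[C@H]2C[C@@H]([C@@H]1C)C2(C)C)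
Why: Brown asymmetric allylboration through a closed chair transition state, in which the isopinocampheyl groups of the (−)-α-pinene-derived reagent 8 should deliver allyl to the Re face of the enal and so set C16 as R, followed by alkaline peroxide cleavage of the borinate; the neutral reagent leaves the acidic sulfone untouched.

**Step 5**
Reactants: 10 (R)-allylic alcohol; 11 triethyl orthoacetate
Product: 14 ethyl (3R,6E)-3-[(2E)-hexa-2,5-dien-2-yl]-6-methyl-8-(phenylsulfonyl)oct-6-enoate, via mixed orthoester 12 (not isolated), via ketene acetal 13 (not isolated)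
Conditions: 11 (excess), EtCO2H (cat.), 135 °C, EtOH distilled off
Reagents that add atoms: triethyl orthoacetate 11, CC(OCC)(OCC)OCC
Why: Johnson orthoester Claisen rearrangement, in which ketene acetal 13 reorganises through a chair transition state with the C16 allyl substituent equatorial, so that the E C15=C16 alkene forms and the C16 configuration is transferred suprafacially to C1 (R); the weakly acidic conditions avoid the amide bases that the sulfone could not survive.

**Step 6**
Reactants: 14 Claisen ester; 15 2-methyl-2-butene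
Product: 16 ethyl (3R,6E)-6-methyl-3-[(2E)-6-methylhepta-2,5-dien-2-yl]-8-(phenylsulfonyl)oct-6-enoate
Conditions: 15 (excess), second-generation Grubbs catalyst RuCl2(=CHPh)(H2IMes)(PCy3) (cat.), CH2Cl2, 40 °C
Reagents that add atoms: 2-methyl-2-butene 15, CC=C(C)C
Why: Olefin cross-metathesis of the only monosubstituted alkene with excess 2-methyl-2-butene should turn the allyl terminus into the isopropylidene group, the trisubstituted alkenes being inert to the catalyst.

**Step 7**
Reactants: 16 prenylated ester
Product: 17 (3R,6E)-6-methyl-3-[(2E)-6-methylhepta-2,5-dien-2-yl]-8-(phenylsulfonyl)oct-6-enal (C3 aldehyde)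
Conditions: i-Bu2AlH, CH2Cl2, −78 °C; MeOH, aq. potassium sodium tartrate
Reagents that add atoms: none
Why: Partial ester reduction with i-Bu2AlH at −78 °C stops at the aluminium hemiacetal, which releases the aldehyde on work-up; C1 is β to the carbonyl and cannot epimerise.

**Step 8**
Reactants: 17 C3 aldehyde; 18 ethyltriphenylphosphonium iodide
Product: 22 (Z)-vinyl iodide with C2–C3H=C4(CH3)I, via ethylidene ylide 19 (not isolated), via iodophosphonium salt 20 (not isolated), via iodo ylide 21 (not isolated)
Conditions: 18, n-BuLi, THF, 0 °C; I2, −78 °C; NaN(SiMe3)2, −78 → −20 °C; then 17, −78 → −20 °C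
Reagents that add atoms: ethyltriphenylphosphonium iodide 18, CC[P+](c1ccccc1)(c1ccccc1)c1ccccc1.[I-]; iodine, II (both delivered as ylide 21, CC(I)=P(c1ccccc1)(c1ccccc1)c1ccccc1)
Why: Stork–Zhao-type Wittig olefination with the α-iodo ylide 21, which should give the (Z)-2-iodo-2-alkene (iodine cis to C2) under kinetic control; the ylide is a weaker base than the sulfonyl carbanion, so C10 is not deprotonated.

**Step 9**
Reactants: 22 (Z)-vinyl iodide; 23 acrolein diethyl acetal
Product: 25 diethyl acetal of the C7 aldehyde, via alkylborane 24 (not isolated)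
Conditions: 23, 9-BBN-H, THF, 0 °C → rt; then 22, PdCl2(dppf) (cat.), AsPh3, Cs2CO3, DMF/H2O, rt
Reagents that add atoms: acrolein diethyl acetal 23, C=CC(OCC)OCC (delivered as borane 24, CCOC(CCB1C2CCCC1CCC2)OCC)
Why: B-alkyl Suzuki–Miyaura coupling, in which anti-Markovnikov hydroboration gives primary borane 24 that couples at C4 with retention of alkene geometry (C2 cis to C5), oxidative addition into the C–I bond being much faster than ionisation of the allylic sulfone.

**Step 10**
Reactants: 25 diethyl acetal
Product: 26 (4Z,7R,10E)-4,10-dimethyl-7-[(2E)-6-methylhepta-2,5-dien-2-yl]-12-(phenylsulfonyl)dodeca-4,10-dienal (C7 aldehyde)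
Conditions: PPTS, acetone/H2O, 50 °C
Reagents that add atoms: water, O
Why: Mild acid-catalysed acetal hydrolysis should free the C7 aldehyde without moving the skipped diene or the Z alkene.

**Step 11**
Reactants: 26 C7 aldehyde; 27 methyl acrylate
Product: 28 Baylis–Hillman alcohol (both C7 epimers)
Conditions: 27 (excess), DABCO, MeOH, rt, several days
Reagents that add atoms: methyl acrylate 27, C=CC(=O)OC
Why: Morita–Baylis–Hillman reaction, in which the DABCO–acrylate zwitterion adds to the unhindered aliphatic aldehyde and proton transfer then releases the amine; C7 forms as both epimers, which is immaterial because it becomes sp2 in step 13.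

**Step 12**
Reactants: 28 Baylis–Hillman alcohol
Product: 29 Baylis–Hillman methyl carbonate (both C7 epimers)
Conditions: ClCO2Me, pyridine, DMAP (cat.), CH2Cl2, 0 °C
Reagents that add atoms: methyl chloroformate, COC(=O)Cl
Why: O-acylation of the secondary allylic alcohol with a chloroformate under DMAP catalysis should give the carbonate leaving group without allylic transposition at 0 °C.

**Step 13**
Reactants: 29 Baylis–Hillman methyl carbonate
Product: 32 macrocyclic sulfonyl methyl ester (both C10 epimers), via lithiated sulfone 30 (not isolated), via ring enolate 31 (not isolated)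
Conditions: LiN(SiMe3)2 (1.1 equiv), THF, −78 → 0 °C; 29 added slowly to the base, about 0.002 M; aq. NH4Cl
Reagents that add atoms: none
Why: Proposed new method: LiN(SiMe3)2 should remove a proton from C10 (α to sulfonyl and allylic, the most acidic C–H of 29), the carbanion 30 adds through C10 to the unsubstituted acrylate terminus C9, and the ester enolate 31 expels methyl carbonate from C7 (E1cB), moving the alkene to C7=C8; the closest known reactions are the intermolecular addition–elimination of stabilised carbanions on Baylis–Hillman carbonates and the macrocyclising alkylation of allyl sulfone anions by allylic halides used for 14-membered terpenoid rings. The ring closes by a 14-endo-trig conjugate addition. C10 becomes a stereocentre without control, which is harmless because the sulfonyl group is removed in step 15, and C1 is not touched. Attack through C10 and not C12 is secured by the fully substituted γ-carbon C12. The alkene geometry (C6 cis to C9, ester trans to C6) should follow from allylic strain in the eliminating enolate, as in open-chain cases. Ring closure over oligomerisation is secured by slow addition at high dilution, and the carbonate has no acidic hydrogen to quench the carbanion.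

**Step 14**
Reactants: 32 macrocyclic sulfonyl methyl ester
Product: 34 macrocyclic sulfonyl acid (both C10 epimers), via sodium carboxylate 33 (not isolated)
Conditions: NaOH, THF/MeOH/H2O, 40 °C; then dilute HCl
Reagents that add atoms: sodium hydroxide, [Na+].[OH-]
Why: Saponification of the conjugated methyl ester by hydroxide (acyl substitution) gives the sodium carboxylate, which is acidified to the free acid; it is done before desulfonylation so that the carboxyl group meets the hydride reagent as its unreactive salt, and the C10 epimers need no control.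

**Step 15**
Reactants: 34 macrocyclic sulfonyl acid
Product: 37 target acid CNP0112585.1, via lithium sulfonyl carboxylate 35 (not isolated), via lithium salt 36 (not isolated)
Conditions: PdCl2(dppp) (cat.), LiBHEt3 (excess), THF, 0 °C → rt; then dilute HCl
Reagents that add atoms: none
Why: Palladium-catalysed hydride desulfonylation of an allylic sulfone, in which the first equivalent of LiBHEt3 turns the acid into its lithium carboxylate 35, which resists reduction, and zerovalent palladium formed from PdCl2(dppp) then ionises the C10–S bond; the dppp-ligated π-allyl complex should take up hydride at the less substituted terminus C10, so that the E C11=C12 alkene stays in place and the C10 stereocentre disappears.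

**Compound list**

1 | geranyl bromide, (2E)-1-bromo-3,7-dimethylocta-2,6-diene | CC(C)=CCC/C(C)=C/CBr | starting material
2 | sodium benzenesulfinate | [Na+].[O-]S(=O)c1ccccc1 | starting material
3 | geranyl phenyl sulfone, [(2E)-3,7-dimethylocta-2,6-dienyl]sulfonylbenzene | CC(C)=CCC/C(C)=C/CS(=O)(=O)c1ccccc1 | intermediate
4 | (2E,6E)-2,6-dimethyl-8-(phenylsulfonyl)octa-2,6-dien-1-ol | OC/C(C)=C/CC/C(C)=C/CS(=O)(=O)c1ccccc1 | intermediate
5 | (2E,6E)-2,6-dimethyl-8-(phenylsulfonyl)octa-2,6-dienal | O=C/C(C)=C/CC/C(C)=C/CS(=O)(=O)c1ccccc1 | intermediate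
6 | (+)-B-methoxydiisopinocampheylborane, from (−)-α-pinene | COB([C@H]1C[C@H]2C[C@@H]([C@@H]1C)C2(C)C)[C@H]1C[C@H]2C[C@@H]([C@@H]1C)C2(C)C | starting material
7 | allylmagnesium bromide | C=CC[Mg]Br | starting material
8 | B-allyldiisopinocampheylborane of the (−)-α-pinene series | C=CCB([C@H]1C[C@H]2C[C@@H]([C@@H]1C)C2(C)C)[C@H]1C[C@H]2C[C@@H]([C@@H]1C)C2(C)C | intermediate
9 | O-(diisopinocampheylboryl) derivative of alcohol 10 (borinate) | C=CC[C@@H](OB([C@H]1C[C@H]2C[C@@H]([C@@H]1C)C2(C)C)[C@H]1C[C@H]2C[C@@H]([C@@H]1C)C2(C)C)/C(C)=C/CC/C(C)=C/CS(=O)(=O)c1ccccc1 | intermediate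
10 | (4R,5E,9E)-5,9-dimethyl-11-(phenylsulfonyl)undeca-1,5,9-trien-4-ol | C=CC[C@@H](O)/C(C)=C/CC/C(C)=C/CS(=O)(=O)c1ccccc1 | intermediate
11 | triethyl orthoacetate | CC(OCC)(OCC)OCC | starting material
12 | mixed orthoester, 1,1-diethoxyethyl ether of 10 | CC(OCC)(OCC)O[C@H](CC=C)/C(C)=C/CC/C(C)=C/CS(=O)(=O)c1ccccc1 | intermediate
13 | ketene acetal, 1-ethoxyvinyl ether of 10 | C=C(OCC)O[C@H](CC=C)/C(C)=C/CC/C(C)=C/CS(=O)(=O)c1ccccc1 | intermediate
14 | ethyl (3R,6E)-3-[(2E)-hexa-2,5-dien-2-yl]-6-methyl-8-(phenylsulfonyl)oct-6-enoate | C=CC/C=C(\C)[C@H](CC/C(C)=C/CS(=O)(=O)c1ccccc1)CC(=O)OCC | intermediate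
15 | 2-methyl-2-butene | CC=C(C)C | starting material
16 | ethyl (3R,6E)-6-methyl-3-[(2E)-6-methylhepta-2,5-dien-2-yl]-8-(phenylsulfonyl)oct-6-enoate | CC(C)=CC/C=C(\C)[C@H](CC/C(C)=C/CS(=O)(=O)c1ccccc1)CC(=O)OCC | intermediate
17 | (3R,6E)-6-methyl-3-[(2E)-6-methylhepta-2,5-dien-2-yl]-8-(phenylsulfonyl)oct-6-enal | CC(C)=CC/C=C(\C)[C@H](CC/C(C)=C/CS(=O)(=O)c1ccccc1)CC=O | intermediate
18 | ethyltriphenylphosphonium iodide | CC[P+](c1ccccc1)(c1ccccc1)c1ccccc1.[I-] | starting material
19 | ethylidenetriphenylphosphorane | CC=P(c1ccccc1)(c1ccccc1)c1ccccc1 | intermediate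
20 | (1-iodoethyl)triphenylphosphonium iodide | CC(I)[P+](c1ccccc1)(c1ccccc1)c1ccccc1.[I-] | intermediate
21 | (1-iodoethylidene)triphenylphosphorane | CC(I)=P(c1ccccc1)(c1ccccc1)c1ccccc1 | intermediate
22 | phenyl (2E,6R,8Z)-9-iodo-3-methyl-6-[(2E)-6-methylhepta-2,5-dien-2-yl]deca-2,8-dienyl sulfone | CC(C)=CC/C=C(\C)[C@H](CC/C(C)=C/CS(=O)(=O)c1ccccc1)C/C=C(/C)I | intermediate
23 | acrolein diethyl acetal, 3,3-diethoxyprop-1-ene | C=CC(OCC)OCC | starting material
24 | B-(3,3-diethoxypropyl)-9-borabicyclo[3.3.1]nonane | CCOC(CCB1C2CCCC1CCC2)OCC | intermediate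
25 | phenyl (2E,6R,8Z)-12,12-diethoxy-3,9-dimethyl-6-[(2E)-6-methylhepta-2,5-dien-2-yl]dodeca-2,8-dienyl sulfone | CC(C)=CC/C=C(\C)[C@H](CC/C(C)=C/CS(=O)(=O)c1ccccc1)C/C=C(/C)CCC(OCC)OCC | intermediate
26 | (4Z,7R,10E)-4,10-dimethyl-7-[(2E)-6-methylhepta-2,5-dien-2-yl]-12-(phenylsulfonyl)dodeca-4,10-dienal | CC(C)=CC/C=C(\C)[C@H](CC/C(C)=C/CS(=O)(=O)c1ccccc1)C/C=C(/C)CCC=O | intermediate
27 | methyl acrylate | C=CC(=O)OC | starting material
28 | methyl (6Z,9R,12E)-3-hydroxy-6,12-dimethyl-2-methylidene-9-[(2E)-6-methylhepta-2,5-dien-2-yl]-14-(phenylsulfonyl)tetradeca-6,12-dienoate, both C3 (ring C7) epimers | CC(C)=CC/C=C(\C)[C@H](CC/C(C)=C/CS(=O)(=O)c1ccccc1)C/C=C(/C)CCC(O)C(=C)C(=O)OC | intermediate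
29 | methyl carbonate of 28, both C7 epimers (seco precursor) | CC(C)=CC/C=C(\C)[C@H](CC/C(C)=C/CS(=O)(=O)c1ccccc1)C/C=C(/C)CCC(OC(=O)OC)C(=C)C(=O)OC | intermediate
30 | C10-lithiated sulfone of 29 | CC(C)=CC/C=C(\C)[C@H](CC/C(C)=C/[CH-]S(=O)(=O)c1ccccc1)C/C=C(/C)CCC(OC(=O)OC)C(=C)C(=O)OC.[Li+] | intermediate
31 | 14-membered lithium ester enolate with the carbonate still on C7 | CC(C)=CC/C=C(\C)[C@H]1C/C=C(/C)CCC(OC(=O)OC)C(=C([O-])OC)CC(S(=O)(=O)c2ccccc2)/C=C(\C)CC1.[Li+] | intermediate
32 | methyl (1E,5Z,8R,11E)-5,11-dimethyl-8-[(2E)-6-methylhepta-2,5-dien-2-yl]-13-(phenylsulfonyl)cyclotetradeca-1,5,11-triene-1-carboxylate, both C13 (ring C10) epimers | CC(C)=CC/C=C(\C)[C@H]1C/C=C(/C)CC/C=C(/C(=O)OC)CC(S(=O)(=O)c2ccccc2)/C=C(\C)CC1 | intermediate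
33 | sodium carboxylate of sulfonyl acid 34 | CC(C)=CC/C=C(\C)[C@H]1C/C=C(/C)CC/C=C(/C(=O)[O-])CC(S(=O)(=O)c2ccccc2)/C=C(\C)CC1.[Na+] | intermediate
34 | (1E,5Z,8R,11E)-5,11-dimethyl-8-[(2E)-6-methylhepta-2,5-dien-2-yl]-13-(phenylsulfonyl)cyclotetradeca-1,5,11-triene-1-carboxylic acid, both C13 epimers | CC(C)=CC/C=C(\C)[C@H]1C/C=C(/C)CC/C=C(/C(=O)O)CC(S(=O)(=O)c2ccccc2)/C=C(\C)CC1 | intermediate
35 | lithium carboxylate of sulfonyl acid 34 | CC(C)=CC/C=C(\C)[C@H]1C/C=C(/C)CC/C=C(/C(=O)[O-])CC(S(=O)(=O)c2ccccc2)/C=C(\C)CC1.[Li+] | intermediate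
36 | lithium salt of the target acid | CC(C)=CC/C=C(\C)[C@H]1C/C=C(/C)CC/C=C(/C(=O)[O-])CC/C=C(\C)CC1.[Li+] | intermediate
37 | CNP0112585.1, (1E,5Z,8R,11E)-5,11-dimethyl-8-[(2E)-6-methylhepta-2,5-dien-2-yl]cyclotetradeca-1,5,11-triene-1-carboxylic acid | CC(C)=CC/C=C(\C)[C@H]1C/C=C(/C)CC/C=C(/C(=O)O)CC/C=C(\C)CC1 | target

**Step count and risks**

Total step count: 15. Longest linear sequence: 15 steps, from geranyl bromide 1 to 37.

Steps most likely to fail:

1. Step 13 (proposed new method). Intermolecular conjugate addition leading to oligomers, attack of the carbanion or the amide base on the carbonate or acrylate in an unproductive sense, or elimination in the wrong geometric sense could outrun the 14-membered closure. The fallback makes the same C9–C10 bond by known chemistry and sets out from alcohol 28. NBS and Me2S in CH2Cl2 at 0 °C should convert 28 with allylic transposition into the primary allylic bromide, methyl (2Z)-2-(bromomethyl)alk-2-enoate F1, in which the alkene geometry is already fixed. Slow addition of F1 to LiN(SiMe3)2 in THF at high dilution then closes the ring by the established macrocyclising SN2 alkylation of an allyl sulfone anion with an allylic bromide. This comes back to the route at 32.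

2. Step 8. Erosion of the Z selectivity, decomposition of the iodo ylide before it meets the aldehyde, or proton transfer from C10 could leave little usable vinyl iodide. The fallback sets out from aldehyde 17 and builds the Z alkene by a Still–Gennari olefination with methyl 2-[bis(2,2,2-trifluoroethoxy)phosphoryl]propanoate, KN(SiMe3)2 and 18-crown-6 at −78 °C, giving the (Z)-2-methyl enoate F2. Reduction with i-Bu2AlH gives the (Z)-allylic alcohol F3, and CBr4/PPh3 gives the allylic bromide F4. Alkylation of sodium dimethyl malonate, a nucleophile too weakly basic to deprotonate the sulfone, gives the malonate F5. Krapcho demethoxycarbonylation (LiCl, wet DMSO, 150 °C) gives the methyl ester F6, and i-Bu2AlH at −78 °C gives the aldehyde. This comes back to the route at 26 and bypasses steps 8 to 10.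

3. Step 15. Hydride addition to the conjugated carboxylate, capture of the π-allyl intermediate by the neighbouring carboxylate, or loss of the C11=C12 position could spoil the last step. The fallback changes the oxidation level of the substituent on C8 and sets out from ester 32. i-Bu2AlH reduces the ester to the allylic alcohol F7, which carries no reducible carbonyl group. PdCl2(dppp) with LiBHEt3 then removes the sulfonyl group to give the macrocyclic allylic alcohol F8. MnO2 gives the enal F9, and Pinnick oxidation (NaClO2, NaH2PO4, 2-methyl-2-butene, t-BuOH/H2O) gives the acid. This comes back to the route at 37.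

**Further compounds**

F1 | step 13 | methyl (2Z)-2-(bromomethyl)alk-2-enoate corresponding to 28 (C6 cis to CH2Br), seco allylic bromide | CC(C)=CC/C=C(\C)[C@H](CC/C(C)=C/CS(=O)(=O)c1ccccc1)C/C=C(/C)CC/C=C(/C(=O)OC)CBr
F2 | step 8 | methyl (2Z)-2-methyl enoate from 17 (ester cis to C2) | CC(C)=CC/C=C(\C)[C@H](CC/C(C)=C/CS(=O)(=O)c1ccccc1)C/C=C(/C)C(=O)OC
F3 | step 8 | (Z)-allylic alcohol from F2 | CC(C)=CC/C=C(\C)[C@H](CC/C(C)=C/CS(=O)(=O)c1ccccc1)C/C=C(/C)CO
F4 | step 8 | (Z)-allylic bromide from F3 | CC(C)=CC/C=C(\C)[C@H](CC/C(C)=C/CS(=O)(=O)c1ccccc1)C/C=C(/C)CBr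
F5 | step 8 | dimethyl malonate alkylated by F4 | CC(C)=CC/C=C(\C)[C@H](CC/C(C)=C/CS(=O)(=O)c1ccccc1)C/C=C(/C)CC(C(=O)OC)C(=O)OC
F6 | step 8 | methyl ester at C7 from F5 | CC(C)=CC/C=C(\C)[C@H](CC/C(C)=C/CS(=O)(=O)c1ccccc1)C/C=C(/C)CCC(=O)OC
F7 | step 15 | macrocyclic sulfonyl allylic alcohol (CH2OH on C8) | CC(C)=CC/C=C(\C)[C@H]1C/C=C(/C)CC/C=C(/CO)CC(S(=O)(=O)c2ccccc2)/C=C(\C)CC1
F8 | step 15 | desulfonylated macrocyclic allylic alcohol | CC(C)=CC/C=C(\C)[C@H]1C/C=C(/C)CC/C=C(/CO)CC/C=C(\C)CC1
F9 | step 15 | macrocyclic enal (CHO on C8) | CC(C)=CC/C=C(\C)[C@H]1C/C=C(/C)CC/C=C(/C=O)CC/C=C(\C)CC1
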